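**Plan**

1. Ring B is numbered C1 (carries the CH2), C2 (OMe), C3 (prenyl), C4 (OMe), C5 (H), C6 (OH). The retrosynthesis cuts C1–CH2, CH2–C(=O), the C3–CH2 bond of the prenyl group and the prenyl C=C.
2. No ring is built. Ring B is bought as 2,6-dimethoxy-1,4-benzoquinone and kept dearomatized as a p-quinol: allyl adds to the carbonyl between the two methoxy carbons (future C3), and cross-metathesis turns allyl into prenyl.
3. Ring A arrives as an aroylketene (from an acyl Meldrum's acid, which supplies the CH2 carbon) that esterifies the quinol OH. A Carroll-type [3,3] shift then moves the ArC(=O)CH unit from that oxygen to C1, CO2 is lost and ring B aromatizes, freeing the C6 hydroxyl.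
4. Enabling feature: in ring B, C3 (prenyl) is para to C6 (OH) and sits between the two methoxy carbons C2 and C4, so the ring has a local mirror plane through C3 and C6. A quinol at C3 therefore has two equivalent allylic termini (C1 and C5), and the para pair C3/C6 maps onto the two electronically different carbonyls of the quinone.
5. Stereochemistry: none to set. The target has no stereocentre, and the alkene carries two identical methyl groups.
6. The last step removes the two silyl ethers of ring A with fluoride.

Key step: step 6

Remark: 1, 4 and 6 are taken as commercially available; the transient stereocentres of 11 and 12 are written without descriptors because they form as mixtures and are erased.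

**Route**

Step 1
Reactants: 1 2,4-dihydroxybenzoic acid
Product: 2 tert-butyldimethylsilyl 2,4-bis(tert-butyldimethylsilyloxy)benzoate
Conditions: TBSCl (3.3 equiv), imidazole, DMF, rt to 40 °C; non-aqueous work-up (hexane)
Reagents that add atoms: tert-butyldimethylsilyl chloride, CC(C)(C)[Si](C)(C)Cl
Why: Silyl chloride/imidazole silylation caps both phenols, of which the ortho one would otherwise close onto the later ketene, and turns the acid into a silyl ester that can be converted to the acid chloride without acid; no stereocentre is formed.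

Step 2
Reactants: 2 tert-butyldimethylsilyl 2,4-bis(tert-butyldimethylsilyloxy)benzoate
Product: 3 2,4-bis(tert-butyldimethylsilyloxy)benzoyl chloride
Conditions: (COCl)2, DMF (cat.), CH2Cl2, 0 °C to rt; evaporate, use crude
Reagents that add atoms: oxalyl chloride, ClC(=O)C(=O)Cl
Why: Vilsmeier-type activation of a silyl ester by oxalyl chloride/DMF is a known neutral route to acid chlorides that releases TBSCl instead of HCl and so should leave the two aryl silyl ethers untouched.

Step 3
Reactants: 3 2,4-bis(tert-butyldimethylsilyloxy)benzoyl chloride; 4 Meldrum's acid (2,2-dimethyl-1,3-dioxane-4,6-dione)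
Product: 5 5-{[2,4-bis(tert-butyldimethylsilyloxy)phenyl](hydroxy)methylidene}-2,2-dimethyl-1,3-dioxane-4,6-dione
Conditions: pyridine (2.2 equiv), CH2Cl2, 0 °C to rt; cold dilute HCl wash; use without chromatography
Reagents that add atoms: none
Why: C-acylation of the acidic methylene of Meldrum's acid by an acid chloride with pyridine is the standard entry to acyl Meldrum's acids, which are aroylketene precursors; the methylene carbon of 4 becomes the CH2 of the target.

Step 4
Reactants: 6 2,6-dimethoxy-1,4-benzoquinone
Product: 7 4-allyl-4-hydroxy-3,5-dimethoxycyclohexa-2,5-dien-1-one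
Conditions: allylMgBr (1.1 equiv), THF, −78 °C; sat. aq NH4Cl at −78 °C
Reagents that add atoms: allylmagnesium bromide, C=CC[Mg]Br
Why: Grignard 1,2-addition to a quinone carbonyl should occur at the carbonyl between the two methoxy-bearing carbons, because the other carbonyl is deactivated as a doubly vinylogous ester, and at −78 °C the magnesium alkoxide should not undergo an anionic [3,3] shift; the new quaternary carbon lies on the mirror plane and is not a stereocentre.

Step 5
Reactants: 7 4-allyl-4-hydroxy-3,5-dimethoxycyclohexa-2,5-dien-1-one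
Product: 8 4-hydroxy-3,5-dimethoxy-4-(3-methylbut-2-en-1-yl)cyclohexa-2,5-dien-1-one
Conditions: 2-methylbut-2-ene (excess), second-generation Grubbs catalyst RuCl2(=CHPh)(H2IMes)(PCy3) (3 mol %), CH2Cl2, 40 °C
Reagents that add atoms: 2-methylbut-2-ene, CC=C(C)C
Why: Olefin cross-metathesis of a monosubstituted allyl group with excess 2-methylbut-2-ene is the standard way to make a prenyl group, the ring C=C bonds being trisubstituted push–pull enol ethers that the ruthenium carbene should not engage; the new alkene has two identical methyl groups, so no geometry arises.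

Step 6
Reactants: 8 4-hydroxy-3,5-dimethoxy-4-(3-methylbut-2-en-1-yl)cyclohexa-2,5-dien-1-one; 5 5-{[2,4-bis(tert-butyldimethylsilyloxy)phenyl](hydroxy)methylidene}-2,2-dimethyl-1,3-dioxane-4,6-dione
Product: 13 1-[2,4-bis(tert-butyldimethylsilyloxy)phenyl]-2-[6-hydroxy-2,4-dimethoxy-3-(3-methylbut-2-en-1-yl)phenyl]ethan-1-one, via aroylketene 9 (not isolated), via quinol ester 10 (not isolated), via dienone acid 11 (not isolated), via phenol acid 12 (not isolated)
Conditions: 5 (1.1 equiv) added slowly to 8 in PhMe, 100 °C; then 150 °C, sealed tube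
Reagents that add atoms: none
Why: Proposed new method: thermolysis of 5 extrudes acetone and CO2 to give aroylketene 9, which the tertiary quinol hydroxyl of 8 captures as β-keto ester 10; the ester-enol tautomer of 10 is an allyl vinyl ether whose allyl part is C4–C3=C2 of the dienone, so a Carroll rearrangement ([3,3] shift) breaks the C4–O bond and bonds the enol carbon to C2, and the resulting cyclohexa-2,4-dienone 11 enolizes to phenol 12 and loses CO2 as a β-keto acid. The closest known reaction is the thermal Carroll rearrangement of tertiary allylic β-keto esters formed in the flask from acylketene precursors; what is new is that the allyl unit is part of a cross-conjugated cyclohexadienone, so that the shift ends in aromatization. No ring is closed, the six-membered array being only the chair- or boat-like transition state on the ring face that carries the oxygen. The two stereocentres of 11 (ring C2 and the side-chain CH) are not controlled and need not be, since enolization and decarboxylation erase both. The step needs site selectivity and the right [3,3] path: C2 and C6 of 8 are equivalent through the mirror plane that contains C1 and C4, each lying between the carbonyl carbon and a methoxy carbon, so either terminus gives the same substitution pattern, and the competing Cope shift of the C4 side chain into the ring is disfavoured because prenyl would have to bond through its gem-dimethyl terminus, which is why metathesis precedes this step. Staged heating ensures that the only hydroxyl present while the ketene is free is that of the quinol, the ring B phenol appearing only afterwards.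

Step 7
Reactants: 13 1-[2,4-bis(tert-butyldimethylsilyloxy)phenyl]-2-[6-hydroxy-2,4-dimethoxy-3-(3-methylbut-2-en-1-yl)phenyl]ethan-1-one
Product: 14 licoriphenone, 1-(2,4-dihydroxyphenyl)-2-[6-hydroxy-2,4-dimethoxy-3-(3-methylbut-2-en-1-yl)phenyl]ethan-1-one
Conditions: Bu4NF (2.2 equiv), AcOH (2.5 equiv), THF, 0 °C
Reagents that add atoms: none
Why: Fluoride cleavage of aryl silyl ethers, buffered with acetic acid so that the phenoxides are protonated as they form, should free ring A without touching the prenyl group, the methyl ethers or the enolizable ketone.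

**Compound list**

1 | 2,4-dihydroxybenzoic acid | OC(=O)c1ccc(O)cc1O | starting material
2 | tert-butyldimethylsilyl 2,4-bis(tert-butyldimethylsilyloxy)benzoate | CC(C)(C)[Si](C)(C)OC(=O)c1ccc(O[Si](C)(C)C(C)(C)C)cc1O[Si](C)(C)C(C)(C)C | intermediate
3 | 2,4-bis(tert-butyldimethylsilyloxy)benzoyl chloride | ClC(=O)c1ccc(O[Si](C)(C)C(C)(C)C)cc1O[Si](C)(C)C(C)(C)C | intermediate
4 | Meldrum's acid (2,2-dimethyl-1,3-dioxane-4,6-dione) | CC1(C)OC(=O)CC(=O)O1 | starting material
5 | 5-{[2,4-bis(tert-butyldimethylsilyloxy)phenyl](hydroxy)methylidene}-2,2-dimethyl-1,3-dioxane-4,6-dione | CC1(C)OC(=O)C(=C(O)c2ccc(O[Si](C)(C)C(C)(C)C)cc2O[Si](C)(C)C(C)(C)C)C(=O)O1 | intermediate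
6 | 2,6-dimethoxy-1,4-benzoquinone | COC1=CC(=O)C=C(OC)C1=O | starting material
7 | 4-allyl-4-hydroxy-3,5-dimethoxycyclohexa-2,5-dien-1-one | COC1=CC(=O)C=C(OC)C1(O)CC=C | intermediate
8 | 4-hydroxy-3,5-dimethoxy-4-(3-methylbut-2-en-1-yl)cyclohexa-2,5-dien-1-one | COC1=CC(=O)C=C(OC)C1(O)CC=C(C)C | intermediate
9 | aroylketene, 3-[2,4-bis(tert-butyldimethylsilyloxy)phenyl]-3-oxoprop-1-en-1-one (forms in the flask) | O=C=CC(=O)c1ccc(O[Si](C)(C)C(C)(C)C)cc1O[Si](C)(C)C(C)(C)C | intermediate
10 | quinol ester, 2,6-dimethoxy-1-(3-methylbut-2-en-1-yl)-4-oxocyclohexa-2,5-dien-1-yl 3-[2,4-bis(tert-butyldimethylsilyloxy)phenyl]-3-oxopropanoate (forms in the flask) | COC1=CC(=O)C=C(OC)C1(CC=C(C)C)OC(=O)CC(=O)c1ccc(O[Si](C)(C)C(C)(C)C)cc1O[Si](C)(C)C(C)(C)C | intermediate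
11 | dienone acid, 3-[2,4-bis(tert-butyldimethylsilyloxy)phenyl]-2-[2,4-dimethoxy-3-(3-methylbut-2-en-1-yl)-6-oxocyclohexa-2,4-dien-1-yl]-3-oxopropanoic acid (forms in the flask, mixture of stereoisomers) | O=C1C=C(OC)C(CC=C(C)C)=C(OC)C1C(C(=O)O)C(=O)c1ccc(O[Si](C)(C)C(C)(C)C)cc1O[Si](C)(C)C(C)(C)C | intermediate
12 | phenol acid, 3-[2,4-bis(tert-butyldimethylsilyloxy)phenyl]-2-[6-hydroxy-2,4-dimethoxy-3-(3-methylbut-2-en-1-yl)phenyl]-3-oxopropanoic acid (forms in the flask, racemic) | COc1cc(O)c(C(C(=O)O)C(=O)c2ccc(O[Si](C)(C)C(C)(C)C)cc2O[Si](C)(C)C(C)(C)C)c(OC)c1CC=C(C)C | intermediate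
13 | 1-[2,4-bis(tert-butyldimethylsilyloxy)phenyl]-2-[6-hydroxy-2,4-dimethoxy-3-(3-methylbut-2-en-1-yl)phenyl]ethan-1-one | COc1cc(O)c(CC(=O)c2ccc(O[Si](C)(C)C(C)(C)C)cc2O[Si](C)(C)C(C)(C)C)c(OC)c1CC=C(C)C | intermediate
14 | licoriphenone | COc1cc(O)c(CC(=O)c2ccc(O)cc2O)c(OC)c1CC=C(C)C | target

**Step count and risks**

Total step count: 7. Longest linear sequence: 5 steps (1, 2, 3, 6, 7); the quinone branch (steps 4 and 5) joins at step 6.

Steps most likely to fail:

**Step 6 (proposed new method).** Several processes could compete with the intended cascade: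
- the ketene may dimerize or be captured by its own ortho silyloxy group before the hindered tertiary hydroxyl adds;
- the acidic enol 5 may trigger acid-mediated reactions of the quinol;
- the [3,3] shift may be slower than reversible loss of the ketene from 10 or than elimination of the ester.

Fallback: the bond between C1 of ring B and the CH2 is made on the aromatic ring by umpolung instead, setting out from 8 and coming back at 13. Zinc dust in acetic acid should reduce the quinol to 3,5-dimethoxy-4-(3-methylbut-2-en-1-yl)phenol F1. A Mannich reaction (Me2NH, aqueous CH2O, EtOH) at one of its two equivalent ortho positions should give 2-[(dimethylamino)methyl]-3,5-dimethoxy-4-(3-methylbut-2-en-1-yl)phenol F2, and MeI the quaternary salt 1-[6-hydroxy-2,4-dimethoxy-3-(3-methylbut-2-en-1-yl)phenyl]-N,N,N-trimethylmethanaminium iodide F3. Separately, commercial 2,4-dihydroxybenzaldehyde F4 is silylated (TBSCl, imidazole) to 2,4-bis(tert-butyldimethylsilyloxy)benzaldehyde F5. With i-Pr2NEt, F3 should lose trimethylamine to give the ortho-quinone methide 3,5-dimethoxy-6-methylidene-4-(3-methylbut-2-en-1-yl)cyclohexa-2,4-dien-1-one F6. This is acylated at its methylidene carbon by the acyl-anion equivalent formed from F5 and a thiazolium-derived N-heterocyclic carbene, a known carbene-catalysed nucleophilic acylation of ortho-quinone methides, which gives 13.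

**Step 4.** Electron transfer from the Grignard reagent may reduce the quinone, the reagent may attack the vinylogous-ester carbonyl, or the allyl group of the magnesium alkoxide may shift into the ring on warming.

Fallback: the quinol is made by oxidative dearomatization of a phenol instead of addition to a quinone. This leaves the route at 6, which it replaces, and comes back at 7. Commercial 3,5-dimethoxyphenol F7 is silylated (TIPSCl, imidazole) to (3,5-dimethoxyphenoxy)triisopropylsilane F8. Directed ortho-metalation with n-BuLi in THF at 0 °C, between the two methoxy groups because the bulky silyl ether shields the other positions, should give [2,6-dimethoxy-4-(triisopropylsilyloxy)phenyl]lithium F9. Allyl bromide then gives (4-allyl-3,5-dimethoxyphenoxy)triisopropylsilane F10, and Bu4NF gives 4-allyl-3,5-dimethoxyphenol F11. PhI(OAc)2 in aqueous MeCN should add water para to the hydroxyl and give 7.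

**Step 3.** The ortho silyl group may be lost during C-acylation or the acid wash, after which the free phenol would close onto the acyl Meldrum's acid.

Fallback: a neutral ketene precursor is made by a crossed Claisen condensation, setting out from 3 and coming back at 9 within step 6, hence at 13. The lithium enolate of tert-butyl acetate (2 equiv, from LiN(SiMe3)2, THF, −78 °C) should acylate on carbon with 3 to give tert-butyl 3-[2,4-bis(tert-butyldimethylsilyloxy)phenyl]-3-oxopropanoate F12. Heated with 8 in xylene with distillation of tert-butanol, F12 should release the same aroylketene 9 (known thermal transacylation of tert-butyl β-keto esters).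

**Further compounds**

F1 | step 6 | 3,5-dimethoxy-4-(3-methylbut-2-en-1-yl)phenol | COc1cc(O)cc(OC)c1CC=C(C)C
F2 | step 6 | 2-[(dimethylamino)methyl]-3,5-dimethoxy-4-(3-methylbut-2-en-1-yl)phenol | COc1cc(O)c(CN(C)C)c(OC)c1CC=C(C)C
F3 | step 6 | 1-[6-hydroxy-2,4-dimethoxy-3-(3-methylbut-2-en-1-yl)phenyl]-N,N,N-trimethylmethanaminium iodide | COc1cc(O)c(C[N+](C)(C)C)c(OC)c1CC=C(C)C.[I-]
F4 | step 6 | 2,4-dihydroxybenzaldehyde | O=Cc1ccc(O)cc1O
F5 | step 6 | 2,4-bis(tert-butyldimethylsilyloxy)benzaldehyde | O=Cc1ccc(O[Si](C)(C)C(C)(C)C)cc1O[Si](C)(C)C(C)(C)C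
F6 | step 6 | 3,5-dimethoxy-6-methylidene-4-(3-methylbut-2-en-1-yl)cyclohexa-2,4-dien-1-one | C=C1C(=O)C=C(OC)C(CC=C(C)C)=C1OC
F7 | step 4 | 3,5-dimethoxyphenol | COc1cc(O)cc(OC)c1
F8 | step 4 | (3,5-dimethoxyphenoxy)triisopropylsilane | COc1cc(O[Si](C(C)C)(C(C)C)C(C)C)cc(OC)c1
F9 | step 4 | [2,6-dimethoxy-4-(triisopropylsilyloxy)phenyl]lithium | [Li]c1c(OC)cc(O[Si](C(C)C)(C(C)C)C(C)C)cc1OC
F10 | step 4 | (4-allyl-3,5-dimethoxyphenoxy)triisopropylsilane | C=CCc1c(OC)cc(O[Si](C(C)C)(C(C)C)C(C)C)cc1OC
F11 | step 4 | 4-allyl-3,5-dimethoxyphenol | C=CCc1c(OC)cc(O)cc1OC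
F12 | step 3 | tert-butyl 3-[2,4-bis(tert-butyldimethylsilyloxy)phenyl]-3-oxopropanoate | CC(C)(C)OC(=O)CC(=O)c1ccc(O[Si](C)(C)C(C)(C)C)cc1O[Si](C)(C)C(C)(C)C
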